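**Assumption:** the SMILES is read as the all-trans oxolane (2R,3S,4S,5R), with the free phenol on the aryl at C2; both starting materials below are taken as commercial.

## Retrosynthetic overview

1. Target 8 ⇐ mono 4-O-demethylation of the C2-symmetric bis(3,4,5-trimethoxyphenyl) diol 7; the two aryl rings are homotopic, so either one gives 8.
2. 7 ⇐ LiAlH4 reduction of diester 6 ⇐ SN1 cyclodehydration of the 1,4-diaryl-1,4-diol 5. This C–O closure forms the only new ring, the oxolane.
3. 5 ⇐ key step: catalyst-controlled double dynamic-kinetic transfer hydrogenation of the symmetric, stereolabile bis(β-keto ester) 4, which converts an achiral-on-average precursor into one C2-symmetric enantiomer and sets all four stereocentres.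
4. 4 ⇐ oxidative enolate dimerisation of β-keto ester 3 ⇐ crossed Claisen of methyl 3,4,5-trimethoxybenzoate (cheap, gallic-acid derived) with tert-butyl acetate.

## Route

**Step 1**
Reactants: 1 methyl 3,4,5-trimethoxybenzoate; 2 tert-butyl acetate
Product: 3 tert-butyl 3-oxo-3-(3,4,5-trimethoxyphenyl)propanoate
Conditions: LDA (2.1 equiv), 2 (2.1 equiv), THF, −78 °C; then 1, −78 → 0 °C; aq. NH4Cl
Reagents that add atoms: none (all product atoms come from 1 and 2)
Why: crossed Claisen condensation; the non-enolisable aryl ester is acylated by the lithium enolate of 2, and the second equivalent of base drives it by deprotonating the product.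

**Step 2**
Reactants: 3 (2 equiv)
Product: 4 di-tert-butyl 2,3-bis(3,4,5-trimethoxybenzoyl)butanedioate (meso/dl mixture, interconverting through the enols)
Conditions: NaH (1.05 equiv), THF, 0 °C; then I2 (0.5 equiv), 0 °C → rt
Reagents that add atoms: none
Why: classical oxidative dimerisation of a β-keto ester enolate (in situ α-iodination, then SN2 by a second enolate); the stereochemistry of 4 is irrelevant because both α-centres are labile.

**Step 3 (key step)**
Reactants: 4
Product: 5 di-tert-butyl (2R,3R)-2,3-bis[(R)-hydroxy(3,4,5-trimethoxyphenyl)methyl]butanedioate (syn,syn; C2-symmetric)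
Conditions: RuCl[(R,R)-TsDPEN](p-cymene) (2 mol %), HCO2H/Et3N (5:2), DMF, 40 °C
Reagents that add atoms: none (hydrogen only)
Why: Proposed new method: a double Noyori–Ikariya asymmetric transfer hydrogenation with dynamic kinetic resolution on a 2,3-diaroylsuccinate; the closest known reaction is DKR-ATH of single α-substituted β-keto esters and amides, which gives syn β-hydroxy carbonyls. Each aryl ketone is reduced on the same face under catalyst control ((R,R)-catalyst → (R)-carbinol, as for acetophenone), while the adjacent α-centre equilibrates by enolisation and the syn-forming epimer reacts faster. The bulky tert-butyl esters prevent lactonisation after the first reduction, so the two halves react independently and the same sense at both ends gives the C2-symmetric isomer. Mismatched events give meso-type diastereomers that are separated, so ee is amplified.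

**Step 4**
Reactants: 5
Product: 6 di-tert-butyl (2R,3R,4R,5R)-2,5-bis(3,4,5-trimethoxyphenyl)oxolane-3,4-dicarboxylate (all-trans)
Conditions: BF3·OEt2 (1.1 equiv), CH2Cl2, 4 Å MS, −40 → 0 °C; quench Et3N as soon as 5 is consumed
Reagents that add atoms: none
Why: Lewis-acid SN1 cyclodehydration of a 1,4-diaryl-1,4-diol, the standard tetrahydrofuran-lignan closure. One electron-rich benzylic alcohol ionises and the other hydroxyl traps the cation 5-exo with retention at its own carbon. The new C–O bond forms trans to the neighbouring ester, which is both the kinetic and the thermodynamic outcome, so the (R)-carbinol centres become C2/C5 and the ring is all-trans. Hydroxyl trapping is much faster than trapping by the ester carbonyl, hence the low temperature and early quench.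

**Step 5**
Reactants: 6
Product: 7 [(2R,3S,4S,5R)-2,5-bis(3,4,5-trimethoxyphenyl)oxolane-3,4-diyl]dimethanol
Conditions: LiAlH4 (4 equiv), THF, 0 °C → 50 °C; Fieser work-up
Reagents that add atoms: none
Why: hydride reduction of both esters to primary alcohols. No stereocentre is touched; the C3/C4 descriptors change from R to S only because the CIP priorities change.

**Step 6**
Reactants: 7
Product: 8 [(2R,3S,4S,5R)-2-(4-hydroxy-3,5-dimethoxyphenyl)-5-(3,4,5-trimethoxyphenyl)oxolane-3,4-diyl]dimethanol (target)
Conditions: NaSEt (1.5–2 equiv), DMF, 100 °C, stopped at about 50–60 % conversion; mild acidic work-up (aq. NH4Cl); 7 recovered and recycled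
Reagents that add atoms: none
Why: thiolate SN2 O-demethylation of an aryl methyl ether. In a 1,2,3-trimethoxyarene the central, out-of-plane 4-OMe is cleaved selectively. Because the two rings of 7 are homotopic, a single cleavage on either ring gives 8. The step is statistical, so about 45–50 % per pass is the ceiling. The conditions are non-acidic, so the benzylic ether and the stereocentres are not disturbed.

## Compound list

1 | methyl 3,4,5-trimethoxybenzoate | COC(=O)c1cc(OC)c(OC)c(OC)c1 | starting material
2 | tert-butyl acetate | CC(=O)OC(C)(C)C | starting material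
3 | tert-butyl 3-oxo-3-(3,4,5-trimethoxyphenyl)propanoate | COc1cc(cc(OC)c1OC)C(=O)CC(=O)OC(C)(C)C | intermediate
4 | di-tert-butyl 2,3-bis(3,4,5-trimethoxybenzoyl)butanedioate (stereolabile mixture) | COc1cc(cc(OC)c1OC)C(=O)C(C(=O)OC(C)(C)C)C(C(=O)OC(C)(C)C)C(=O)c1cc(OC)c(OC)c(OC)c1 | intermediate
5 | di-tert-butyl (2R,3R)-2,3-bis[(R)-hydroxy(3,4,5-trimethoxyphenyl)methyl]butanedioate | COc1cc(cc(OC)c1OC)[C@H](O)[C@H](C(=O)OC(C)(C)C)[C@@H](C(=O)OC(C)(C)C)[C@@H](O)c1cc(OC)c(OC)c(OC)c1 | intermediate
6 | di-tert-butyl (2R,3R,4R,5R)-2,5-bis(3,4,5-trimethoxyphenyl)oxolane-3,4-dicarboxylate | COc1cc([C@@H]2O[C@@H](c3cc(OC)c(OC)c(OC)c3)[C@H](C(=O)OC(C)(C)C)[C@H]2C(=O)OC(C)(C)C)cc(OC)c1OC | intermediate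
7 | [(2R,3S,4S,5R)-2,5-bis(3,4,5-trimethoxyphenyl)oxolane-3,4-diyl]dimethanol | COc1cc([C@@H]2O[C@@H](c3cc(OC)c(OC)c(OC)c3)[C@H](CO)[C@H]2CO)cc(OC)c1OC | intermediate
8 | [(2R,3S,4S,5R)-2-(4-hydroxy-3,5-dimethoxyphenyl)-5-(3,4,5-trimethoxyphenyl)oxolane-3,4-diyl]dimethanol | COc1cc([C@@H]2O[C@@H](c3cc(OC)c(OC)c(OC)c3)[C@H](CO)[C@H]2CO)cc(OC)c1O | target

## Summary

Total steps: 6. Longest linear sequence: 6 (fully linear; 3 is used twice in Step 2).

Steps most likely to fail, with fallbacks:

1. **Step 3 (double DKR).** Risks are low syn/anti or C2/meso selectivity, slow enolisation of the hindered α-centres, and acid-promoted Paal–Knorr closure of the 1,4-diketone to the furan. Fallback: set the C8/C8′ centres with an auxiliary instead of a catalyst, by double aldol of the dienolate of di-(−)-menthyl succinate with 3,4,5-trimethoxybenzaldehyde to give the C2-symmetric exo,exo-dilactone. LiAlH4 then gives the tetraol, which enters the Step 4 fallback.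
2. **Step 4 (cyclodehydration next to esters).** Risks are tert-butyl ester participation giving the dilactone, Friedel–Crafts closure to an aryltetralin, and E1 loss to the benzylidene succinate. Fallback: change the oxidation level before ring closure. Reduce 5 to the tetraol, acylate only the two primary alcohols (lipase/vinyl acetate), close the oxolane from the ester-free diol (MsCl/Et3N or BF3·OEt2), and let the NaSEt step remove the acetates (7 steps). The primary alcohols must be masked, otherwise the tetraol closes to the furofuran.
3. **Step 6 (statistical mono-demethylation).** Risks are over-demethylation to the bis-phenol and quinone-methide opening of the phenoxide product at 100 °C. Fallback: differentiate the rings from the start. Alkylate the sodium enolate of tert-butyl 3-[4-(benzyloxy)-3,5-dimethoxyphenyl]-3-oxopropanoate with the 2-bromo derivative of 3 to get the unsymmetrical diketo diester, carry it through Steps 3–5, and finish with H2, Pd/C debenzylation.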